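**Retrosynthetic overview** (chain atoms: C1 = CH3 of the ethyl end … C13 = carbon on the pyrone; stereocentres C3 and C9, ketone C6)
1. Target ⇒ C6 carbinol 22 (final MnO2 oxidation) ⇒ C11–C12 diene bond: Pd-catalysed Suzuki–Miyaura coupling of alkenylboronate 21 with iodovinyl pyrone 13.
2. 21 ⇒ C6–C7 bond: hydrozirconation/zinc transmetalation of alkyne 18 and 1,2-addition to enal 3 (C1–C6; C3 from (S)-2-methylbutan-1-ol).
3. 18 ⇒ achiral skipped diyne 17 (all of C7–C11 with its three methyls) by a copper-catalysed enantioselective desymmetrising protoboration that sets C9; 17 ⇐ pent-3-yn-2-ol + propynylmagnesium bromide.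
4. 13: the only ring, the pyrone, is closed early by DBU lactonisation of a diketo ester built from the Claisen dimer of methyl propanoate and (E)-3-iodo-2-methylpropenal (from propargyl alcohol by carboalumination).

Assumption: the sense of induction in step 11 cannot be predicted, so the DTBM-SEGPHOS enantiomer that delivers the (S)-boronate is the one used; the five starting materials 1, 4, 8, 14 and 16 are taken as commercial.

**Step 1**
Reactants: 1 (2S)-2-methylbutan-1-ol
Product: 2 (2S)-2-methylbutanal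
Conditions: TEMPO (1 mol%), KBr (10 mol%), NaOCl (1.1 equiv), NaHCO3, CH2Cl2/H2O, 0 °C, 20 min; used as CH2Cl2 solution
Reagents that add atoms: none
Why: Anelli (TEMPO/NaOCl) oxidation stops at the aldehyde and is fast at 0 °C near pH 9, so the α-stereocentre (C3) is not racemised.

**Step 2**
Reactants: 2 (2S)-2-methylbutanal
Product: 3 (2E,4S)-2,4-dimethylhex-2-enal
Conditions: Ph3P=C(Me)CHO (1.2 equiv), toluene, 90 °C, 16 h
Reagents that add atoms: 2-(triphenylphosphoranylidene)propanal CC(C=O)=P(c1ccccc1)(c1ccccc1)c1ccccc1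
Why: Wittig olefination with the stabilised α-methyl ylide gives the (E)-trisubstituted enal (C4=C5) under neutral conditions that leave C3 untouched.

**Step 3**
Reactants: 4 prop-2-yn-1-ol
Product: 6 (2E)-3-iodo-2-methylprop-2-en-1-ol, via alkenylalane 5 (not isolated)
Conditions: AlMe3 (3 equiv), ZrCp2Cl2 (25 mol%), CH2Cl2, 0 °C → rt; then I2, THF, −30 → 0 °C; aq. NaOH work-up
Reagents that add atoms: trimethylaluminium C[Al](C)C; iodine II
Why: Negishi zirconium-catalysed carboalumination adds Me and Al syn across the alkyne with Al at the terminus, and iodinolysis with retention gives the (E)-iodide that later becomes C12=C13.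

**Step 4**
Reactants: 6 (2E)-3-iodo-2-methylprop-2-en-1-ol
Product: 7 (2E)-3-iodo-2-methylprop-2-enal
Conditions: MnO2 (15 equiv), CH2Cl2, rt, dark
Reagents that add atoms: none
Why: Allylic oxidation with MnO2 is neutral and does not isomerise the vinyl iodide.

**Step 5**
Reactants: 8 methyl propanoate (two molecules)
Product: 9 methyl 2-methyl-3-oxopentanoate
Conditions: NaH (1.1 equiv per 9), cat. MeOH, THF, 65 °C; then AcOH
Reagents that add atoms: none
Why: Claisen self-condensation, driven to completion by deprotonation of the β-keto ester formed.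

**Step 6**
Reactants: 9 methyl 2-methyl-3-oxopentanoate; 7 (2E)-3-iodo-2-methylprop-2-enal
Product: 11 methyl (6E)-5-hydroxy-7-iodo-2,4,6-trimethyl-3-oxohept-6-enoate, via dienolate 10 (not isolated)
Conditions: NaH (1.1 equiv), THF, 0 °C; n-BuLi (1.05 equiv), 0 °C; 7, −78 °C; then AcOH
Reagents that add atoms: none
Why: Weiler dianion aldol: the more reactive γ-carbanion adds 1,2 to the enal; the new sp3 centres are erased in steps 7 and 8.

**Step 7**
Reactants: 11 methyl (6E)-5-hydroxy-7-iodo-2,4,6-trimethyl-3-oxohept-6-enoate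
Product: 12 methyl (6E)-7-iodo-2,4,6-trimethyl-3,5-dioxohept-6-enoate
Conditions: Dess–Martin periodinane (1.5 equiv), CH2Cl2, 0 °C → rt
Reagents that add atoms: none
Why: Dess–Martin oxidation of the secondary alcohol gives the β,δ-diketo ester under neutral conditions.

**Step 8**
Reactants: 12 methyl (6E)-7-iodo-2,4,6-trimethyl-3,5-dioxohept-6-enoate
Product: 13 4-hydroxy-6-[(1E)-1-iodoprop-1-en-2-yl]-3,5-dimethyl-2H-pyran-2-one
Conditions: DBU (2 equiv), toluene, rt → 50 °C; then 1 M HCl
Reagents that add atoms: none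
Why: DBU-mediated enolisation and lactonisation (attack of the δ-enol oxygen on the ester, loss of methanol) closes the 4-hydroxy-2-pyrone ring.

**Step 9**
Reactants: 14 pent-3-yn-2-ol (racemic)
Product: 15 pent-3-yn-2-yl methanesulfonate
Conditions: MsCl (1.2 equiv), Et3N (1.5 equiv), CH2Cl2, −20 °C
Reagents that add atoms: methanesulfonyl chloride CS(=O)(=O)Cl
Why: Sulfonylation turns the secondary propargylic alcohol into a leaving group; used cold and at once.

**Step 10**
Reactants: 15 pent-3-yn-2-yl methanesulfonate; 16 prop-1-yn-1-ylmagnesium bromide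
Product: 17 4-methylhepta-2,5-diyne
Conditions: CuBr·SMe2 (10 mol%), THF, −20 °C → rt; distillation
Reagents that add atoms: none
Why: Copper-catalysed alkynyl Grignard–propargylic sulfonate coupling; direct substitution should win because the alkyne terminus that an SN2′ attack needs is methyl-capped, and racemic 15 is acceptable since 17 is achiral.

**Step 11**
Reactants: 17 4-methylhepta-2,5-diyne
Product: 18 2-[(2Z,4S)-4-methylhept-2-en-5-yn-2-yl]-4,4,5,5-tetramethyl-1,3,2-dioxaborolane
Conditions: CuCl (5 mol%), NaOtBu (5 mol%), DTBM-SEGPHOS (5.5 mol%, whichever enantiomer gives (S)-18), B2pin2 (0.95 equiv), MeOH (2 equiv), THF, −10 → 0 °C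
Reagents that add atoms: bis(pinacolato)diboron CC1(C)OB(OC1(C)C)B1OC(C)(C)C(C)(C)O1
Why: Proposed new method: copper-catalysed enantioselective desymmetrising protoboration of a prochiral 1,4-diyne; the chiral bisphosphine–copper boryl adds syn across one of the two enantiotopic alkynes with boron on the unhindered methyl terminus (C11) and copper on C10, next to the prochiral CH(Me) carbon, so the ligand pocket reads Me against the second propynyl arm in the enantiodetermining insertion, methanolysis of the C–Cu bond releases the alkenylboronate (B trans to C9) and fixes C9 as S, and faster second borylation of the minor enantiomer to the achiral bis-boronate should raise the ee further; the closest known reactions are the achiral copper-catalysed protoboration of internal alkynes and the copper-catalysed desymmetrising azide–alkyne cycloaddition of prochiral diynes.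

**Step 12**
Reactants: 18 2-[(2Z,4S)-4-methylhept-2-en-5-yn-2-yl]-4,4,5,5-tetramethyl-1,3,2-dioxaborolane; 3 (2E,4S)-2,4-dimethylhex-2-enal
Product: 21 (3S,4E,7E,9S,10Z)-3,5,7,9-tetramethyl-11-(4,4,5,5-tetramethyl-1,3,2-dioxaborolan-2-yl)dodeca-4,7,10-trien-6-ol, via alkenylzirconocene 19 (not isolated), via alkenylzinc 20 (not isolated)
Conditions: ZrCp2(H)Cl (1.5 equiv), THF, 45 °C, 1 h; solvent change to CH2Cl2; ZnMe2 (1.5 equiv), −65 °C; 3 (2.0 equiv), 0 °C; H2O work-up; Et3N-deactivated silica
Reagents that add atoms: none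
Why: Syn-hydrozirconation puts Zr on the methyl-bearing alkyne carbon C7 (thermodynamic regiocontrol with excess hydride), and Zr-to-Zn transmetalation followed by 1,2-addition to the enal (Wipf alkenylzinc addition) forms C6–C7 with retention of the (E)-C7=C8 geometry; the C6 carbinol forms as both epimers, which does not matter because it is oxidised in step 14.

**Step 13**
Reactants: 21 (3S,4E,7E,9S,10Z)-3,5,7,9-tetramethyl-11-(4,4,5,5-tetramethyl-1,3,2-dioxaborolan-2-yl)dodeca-4,7,10-trien-6-ol; 13 4-hydroxy-6-[(1E)-1-iodoprop-1-en-2-yl]-3,5-dimethyl-2H-pyran-2-one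
Product: 22 4-hydroxy-6-[(2E,4E,6S,7E,10E,12S)-9-hydroxy-4,6,8,10,12-pentamethyltetradeca-2,4,7,10-tetraen-2-yl]-3,5-dimethyl-2H-pyran-2-one
Conditions: Pd(OAc)2 (5 mol%), SPhos (10 mol%), K3PO4 (4 equiv), THF/H2O (10:1), 40 °C; then pH 4.5 NaH2PO4 buffer
Reagents that add atoms: none
Why: Suzuki–Miyaura coupling forms the C11–C12 diene bond with retention of both alkene geometries; the pyrone is carried as its phosphate-generated pyronate, and C9 is not acidic while C6 is still a carbinol.

**Step 14**
Reactants: 22 4-hydroxy-6-[(2E,4E,6S,7E,10E,12S)-9-hydroxy-4,6,8,10,12-pentamethyltetradeca-2,4,7,10-tetraen-2-yl]-3,5-dimethyl-2H-pyran-2-one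
Product: 23 4-hydroxy-3,5-dimethyl-6-[(2E,4E,6S,7E,10E,12S)-4,6,8,10,12-pentamethyl-9-oxotetradeca-2,4,7,10-tetraen-2-yl]-2H-pyran-2-one
Conditions: MnO2 (25 equiv), CH2Cl2, rt, dark; filtration, no base or acid in isolation
Reagents that add atoms: none
Why: MnO2 oxidises only the bis-allylic alcohol to the cross-conjugated dienone under neutral conditions, so C9 (now γ to the ketone) is not epimerised.

**Compound list**
1 | (2S)-2-methylbutan-1-ol | CC[C@H](C)CO | starting material
2 | (2S)-2-methylbutanal | CC[C@H](C)C=O | intermediate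
3 | (2E,4S)-2,4-dimethylhex-2-enal | CC[C@H](C)/C=C(\C)C=O | intermediate
4 | prop-2-yn-1-ol | C#CCO | starting material
5 | dimethylaluminium (2E)-3-(dimethylalumanyl)-2-methylprop-2-en-1-olate | C[Al](C)OC/C(C)=C/[Al](C)C | intermediate
6 | (2E)-3-iodo-2-methylprop-2-en-1-ol | OC/C(C)=C/I | intermediate
7 | (2E)-3-iodo-2-methylprop-2-enal | O=C/C(C)=C/I | intermediate
8 | methyl propanoate | CCC(=O)OC | starting material
9 | methyl 2-methyl-3-oxopentanoate | CCC(=O)C(C)C(=O)OC | intermediate
10 | sodium lithium 1-methoxy-2-methylpenta-1,3-diene-1,3-diolate (dienolate of 9) | CC=C([O-])C(C)=C([O-])OC.[Na+].[Li+] | intermediate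
11 | methyl (6E)-5-hydroxy-7-iodo-2,4,6-trimethyl-3-oxohept-6-enoate (diastereomer mixture) | COC(=O)C(C)C(=O)C(C)C(O)/C(C)=C/I | intermediate
12 | methyl (6E)-7-iodo-2,4,6-trimethyl-3,5-dioxohept-6-enoate | COC(=O)C(C)C(=O)C(C)C(=O)/C(C)=C/I | intermediate
13 | 4-hydroxy-6-[(1E)-1-iodoprop-1-en-2-yl]-3,5-dimethyl-2H-pyran-2-one | I/C=C(\C)c1oc(=O)c(C)c(O)c1C | intermediate
14 | pent-3-yn-2-ol (racemic) | CC#CC(C)O | starting material
15 | pent-3-yn-2-yl methanesulfonate (racemic) | CC#CC(C)OS(C)(=O)=O | intermediate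
16 | prop-1-yn-1-ylmagnesium bromide | CC#C[Mg]Br | starting material
17 | 4-methylhepta-2,5-diyne | CC#CC(C)C#CC | intermediate
18 | 2-[(2Z,4S)-4-methylhept-2-en-5-yn-2-yl]-4,4,5,5-tetramethyl-1,3,2-dioxaborolane | CC#C[C@@H](C)/C=C(\C)B1OC(C)(C)C(C)(C)O1 | intermediate
19 | chlorobis(cyclopentadienyl)[(2E,4S,5Z)-4-methyl-6-(4,4,5,5-tetramethyl-1,3,2-dioxaborolan-2-yl)hepta-2,5-dien-2-yl]zirconium | C/C(=C\[C@@H](C)/C=C(\C)B1OC(C)(C)C(C)(C)O1)[Zr](Cl)(C1C=CC=C1)C1C=CC=C1 | intermediate
20 | methyl[(2E,4S,5Z)-4-methyl-6-(4,4,5,5-tetramethyl-1,3,2-dioxaborolan-2-yl)hepta-2,5-dien-2-yl]zinc | C/C(=C\[C@@H](C)/C=C(\C)B1OC(C)(C)C(C)(C)O1)[Zn]C | intermediate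
21 | (3S,4E,7E,9S,10Z)-3,5,7,9-tetramethyl-11-(4,4,5,5-tetramethyl-1,3,2-dioxaborolan-2-yl)dodeca-4,7,10-trien-6-ol (both C6 epimers) | CC[C@H](C)/C=C(\C)C(O)/C(C)=C/[C@@H](C)/C=C(\C)B1OC(C)(C)C(C)(C)O1 | intermediate
22 | 4-hydroxy-6-[(2E,4E,6S,7E,10E,12S)-9-hydroxy-4,6,8,10,12-pentamethyltetradeca-2,4,7,10-tetraen-2-yl]-3,5-dimethyl-2H-pyran-2-one (both carbinol epimers) | CC[C@H](C)/C=C(\C)C(O)/C(C)=C/[C@@H](C)/C=C(C)/C=C(\C)c1oc(=O)c(C)c(O)c1C | intermediate
23 | 4-hydroxy-3,5-dimethyl-6-[(2E,4E,6S,7E,10E,12S)-4,6,8,10,12-pentamethyl-9-oxotetradeca-2,4,7,10-tetraen-2-yl]-2H-pyran-2-one | CC[C@H](C)/C=C(\C)C(=O)/C(C)=C/[C@@H](C)/C=C(C)/C=C(\C)c1oc(=O)c(C)c(O)c1C | target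

**Totals**
Total step count: 14.
Longest linear sequence: 7 steps (4 → 6 → 7 → 11 → 12 → 13 → 22 → 23), half of the total.

**Three steps most likely to fail**

Step 10 (SN2 against SN2′ at the secondary propargylic carbon; base-induced isomerisation of the skipped diyne). The fallback sets out from 14 and 16 and comes back at 17, replacing the copper coupling by a Nicholas reaction. Compound 14 and Co2(CO)8 in CH2Cl2 at rt give hexacarbonyl[μ-(pent-3-yn-2-ol)]dicobalt F1. Compound 16 (3 equiv) and AlCl3 in THF/toluene give tri(prop-1-yn-1-yl)aluminium F2. Lewis-acid-promoted replacement of the hydroxyl of F1 by a propynyl group of F2 (BF3·OEt2, CH2Cl2, −78 °C) gives hexacarbonyl[μ-(4-methylhepta-2,5-diyne)]dicobalt F3; the cobalt cluster blocks the allenyl pathway. Oxidative decomplexation with (NH4)2Ce(NO3)6 in acetone at −10 °C releases 17.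

Step 11 (the proposed new desymmetrisation; enantioselectivity or mono/bis control may fall short). The fallback sets out from 17 and comes back at 18 using only known chemistry. Protoboration of 17 with the achiral catalyst CuCl(IMes) (IMes = 1,3-dimesitylimidazol-2-ylidene)/NaOtBu, B2pin2 and MeOH in THF, the established copper-catalysed protoboration of internal alkynes, gives racemic 2-[(2Z)-4-methylhept-2-en-5-yn-2-yl]-4,4,5,5-tetramethyl-1,3,2-dioxaborolane F4. F4 is resolved by preparative chiral supercritical-fluid chromatography on an amylose tris(3,5-dimethylphenylcarbamate) phase; the (S)-enantiomer is 18. The absolute configuration is checked at the stage of 21 against material made from 3.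

Step 12 (regiocontrol of the hydrozirconation next to a branched carbon, and survival of the boronate through the Zr/Zn sequence). The fallback sets out from 18 and comes back at 21, replacing the alkenylzinc addition by an isolated vinyl iodide and a chromium-mediated coupling. Hydrozirconation of 18 (ZrCp2(H)Cl, THF, 45 °C) followed by I2 at 0 °C gives 2-[(2Z,4S,5E)-6-iodo-4-methylhepta-2,5-dien-2-yl]-4,4,5,5-tetramethyl-1,3,2-dioxaborolane F5, which can be purified from any regioisomer. Nozaki–Hiyama–Kishi coupling of F5 with 3 (CrCl2 4 equiv, NiCl2 1 mol%, DMSO, rt) gives 21.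

**Further compounds**
F1 | step 10 | hexacarbonyl[μ-(pent-3-yn-2-ol)]dicobalt | CC(O)C12C3(C)[Co]1(=C=O)(=C=O)(=C=O)[Co]23(=C=O)(=C=O)=C=O
F2 | step 10 | tri(prop-1-yn-1-yl)aluminium | CC#C[Al](C#CC)C#CC
F3 | step 10 | hexacarbonyl[μ-(4-methylhepta-2,5-diyne)]dicobalt | CC#CC(C)C12C3(C)[Co]1(=C=O)(=C=O)(=C=O)[Co]23(=C=O)(=C=O)=C=O
F4 | step 11 | racemic 2-[(2Z)-4-methylhept-2-en-5-yn-2-yl]-4,4,5,5-tetramethyl-1,3,2-dioxaborolane | CC#CC(C)/C=C(\C)B1OC(C)(C)C(C)(C)O1
F5 | step 12 | 2-[(2Z,4S,5E)-6-iodo-4-methylhepta-2,5-dien-2-yl]-4,4,5,5-tetramethyl-1,3,2-dioxaborolane | C/C(I)=C\[C@@H](C)/C=C(\C)B1OC(C)(C)C(C)(C)O1
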